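Remark: atoms are numbered as in germacranolides (ring C1–C10, lactone carbons C11–C13). Read from its SMILES, the target is 6S,7S,8S,9R with a Z double bond C1=C10 and an E double bond C4=C5. The C-silylated alkynol 1 is assumed to be a catalogue compound.

## Analysis of the target

CNP0303917.1 (32) is a germacranolide: a ten-membered carbocycle C1–C10 fused across C6–C7 to an α-methylene-γ-butyrolactone (C11=C13, C12 carbonyl, ring oxygen on C6). The carbocycle holds two methyl-bearing trisubstituted alkenes of opposite geometry: C1=C10 is Z (C2 and C9 cis) and C4=C5 is E (C3 and C6 trans, the C4 methyl cis to C6). All oxygen sits on four contiguous stereocentres: the lactone oxygen on C6, a tertiary hydroxyl on the fully substituted C7, a free secondary hydroxyl on C8 and the angelate on C9. Along C6–C9 the oxygens are threo (C6/C7), erythro (C7/C8) and threo (C8/C9); the lactone is cis-fused, and the C8/C9 pair has the configuration of D-tartaric acid. Sensitive groups are the α-methylene lactone (Michael acceptor), the angelate (Z to E isomerisation, acyl shift to the neighbouring C8 hydroxyl), the 1,5-diene in a medium ring (acid-induced transannular cyclisation, Cope rearrangement on heating) and the allylic C–O bonds at C6 and C9. The difficulty lies in closing a ten-membered ring that contains an E-trisubstituted alkene, in setting the quaternary carbinol C7 between two other carbinols, and in telling four oxygens apart. The strategy rests on one feature: C6 is an allylic carbinol on the E alkene C4=C5 with the C4 methyl cis to it, which is the result of adding a carbonyl carbon and a methyl group to the same side of a terminal alkyne C4≡C5.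

## Retrosynthetic reasoning

**Silyl ethers last (32 from 31).** The free C8 hydroxyl next to the angelate invites acyl migration, and the free C7/C8 diol would compete in every acylation and oxidation. Both hydroxyls therefore stay silylated to the end and are released together by fluoride under slightly acidic conditions, which the lactone, the ester and the diene tolerate.

**Angelate (31 from 28 and 29).** The C9–O acyl bond is cut late. An enoate would compete with the alkyne at nickel in the ring closure, and the Z ester survives few further operations. The forward step has to acylate a hindered allylic alcohol without Z to E isomerisation, with C8 blocked.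

**Lactone and benzylic ethers (28 from 27, 27 from 25, 25 from 24).** The C12–O6 bond of the lactone is traced back to a 2-methylene-1,4-diol, so that the lactone forms by oxidation of the primary allylic alcohol and the C6 configuration is kept. C12 is masked as a 4-methoxybenzyl ether and C9 as a 2-naphthylmethyl ether. The first is removed oxidatively before the second, which gives the order lactone first, angelate second, with no further differentiation.

**Ring closure (24 from 23).** Two bonds are cut at once, C5–C6 and C4–CH3. Cutting here, and not at C2–C3 or at an alkene, removes the need for a separately made E-alkenyl halide: the E geometry, the C6 carbinol and the ten-membered ring all arise in one event from a linear aldehyde with a terminal alkyne. The forward reaction has to join the aldehyde carbon to the terminal alkyne carbon, place the methyl on the internal carbon on the same side, and do so intramolecularly.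

**C6–C7 bond (23 from 22 and 21, 21 from 19).** The aldehyde carbon C6 is traced to a hydroxymethyl group added to the C7 ketone of enone 19. Adding C6 last (and C11 before it) is chosen because attack anti to the C8 silyloxy group (Felkin–Anh) then gives the required C7 configuration; the reverse order would need the opposite face. C7 and C8 are carried as two separate silyl ethers and not as one five-membered silylene bridge, because such a bridge over a 1,2-diol is strained and easily opened, and because the bulky non-chelating silyl ether on O8 is the control element for this addition.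

**C7–C11 bond (19 from 18, 18 from 16 and 5 through 17).** The 2-propenyl unit with its C12 ether is attached as an alkenyllithium to the C7 aldehyde 16. The carbinol formed is oxidised at once, so no selectivity is needed.

**C10=C1 alkene (16 from 15, 15 from 13 and 3).** The Z alkene is cut to the α-alkoxy methyl ketone 13 and a non-stabilised ylide. An α-alkoxy ketone directs the ylide substituent cis to the oxygenated carbon, which is the Z isomer required. The alkyne is carried C-silylated so that it survives the organometallic steps.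

**C7–C10 from the chiral pool (13 from 11, 11 from 9, 9 from 8, 8 from 6).** C8 and C9 are the two stereocentres of diethyl D-tartrate 6. Mono-etherification of the C2-symmetric diol places the naphthylmethyl group on O9 in one step. The remaining free hydroxyl then directs reduction of the adjacent ester only, which tells the two ends apart: C7 becomes a primary alcohol and C10 stays an ester for conversion to the methyl ketone.

**Side pieces (3 from 2 from 1; 5 from 4).** The phosphonium salt and the bromoallyl ether are each one or two routine steps from catalogue compounds.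

## Alternatives that were turned down

**Alternative 1:** The lactone bond C7–C11 is disconnected, with C5–C10 taken from a hexopyranoside. In the forward sense a dirhodium carboxylate would decompose the 2-O-diazo(phosphono)acetyl 3,4-O-isopropylidene galactopyranoside A1. The carbenoid inserts into the neighbouring C3–H bond (target C7–H) with retention and gives the cis-fused γ-lactone phosphonate A2; the phosphonate later supplies the exo-methylene.
- For: the fully substituted C7 is fixed by retention from a sugar stereocentre, the cis ring fusion is enforced by the five-membered transition state, and C6, C8 and C9 come from the pool. On the configuration of C6 and C7 this is stronger than the chosen route, where C7 depends on a Felkin–Anh addition (step 12) and C6 on the facial selectivity of the ring closure (step 15).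
- Against: the step forms no bond of the ten-membered ring. The pyranose must still be opened, both of its termini turned into methyl-bearing alkenes of opposite geometry, the C2–C3 unit added and the medium ring closed, so the hardest problem is only postponed. The anomeric C–H is equally placed for γ-lactone formation and is more activated, so the site of insertion is not secure.
- Comparison: the chosen strategy takes C8 and C9 from 6 and spends its key step on the ring and the E alkene at once, which is shorter and puts the risk in a single step.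

**Alternative 2:** The σ bonds C1–C10 and C4–C5 are disconnected. Irradiation near 350 nm would join cyclohexenone A3 and 1-methylcyclobutene A4 to the cis,anti,cis photoadduct A5, and later thermolysis would cleave the cyclobutane in the other sense to open the ten-membered 1,5-diene.
- For: the whole carbocycle is built from a six-membered ring, on which C6–C9 can be set with ordinary cyclohexane control, and no medium-ring closure is needed. On ring formation as such this is stronger than any direct ten-membered closure, the chosen one included.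
- Against: the orientation of the unsymmetrical cyclobutene decides whether the methyl ends on C4, and nothing in A3 controls it. The alkene geometries after cycloreversion follow from orbital symmetry and ring fusion, not from design. The temperature needed invites Cope rearrangement of the 1,5-diene and endangers the ether and amide groups. C9 remains a ketone to be reduced in a flexible ring.
- Comparison: the chosen route sets each alkene by a separate, mechanistically fixed event near room temperature (Wittig for Z, cis addition across the alkyne for E).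

**Alternative 3:** The C7–C8 bond and the C11=C13 alkene are disconnected by a [2,3]-Wittig ring contraction. A hindered potassium amide would enolise the C9 ketone of the thirteen-membered ether A6 towards C8; the enolate carbon attacks C7 of the silyl enol ether while the O–C13 bond breaks, giving the ten-membered hydroxy ketone A7.
- For: contraction of a larger ring avoids the entropic cost of direct closure, and C7, C8 and the exo-methylene arise together. In bonds and stereocentres made at the most crowded site this is stronger than the chosen key step.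
- Against: the migration terminus C7 is a fully substituted enol ether carbon, and two adjacent stereocentres (one quaternary) would depend on enolate geometry and a transannular transition state. [1,2]-Shift and β-elimination of the α-alkoxy enolate compete. A6 is itself a demanding macrocycle. A7 still has the C9 ketone and the wrong C6 configuration.
- Comparison: the chosen route takes C8 and C9 from 6 without risk, and its ring-closure precursor 23 is linear and reached by standard steps.

Key step: step 15

## Route

Step 1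
Reactants: 1 5-(trimethylsilyl)pent-4-yn-1-ol
Product: 2 (5-iodopent-1-yn-1-yl)trimethylsilane
Conditions: I2, PPh3, imidazole, CH2Cl2, 0 °C to rt
Reagents that add atoms: iodine, [I][I]
Why: Appel-type iodination of a primary alcohol by SN2 displacement of the alkoxyphosphonium group; the alkynylsilane is inert.

Step 2
Reactants: 2 (5-iodopent-1-yn-1-yl)trimethylsilane
Product: 3 triphenyl[5-(trimethylsilyl)pent-4-yn-1-yl]phosphonium iodide
Conditions: PPh3, MeCN, reflux
Reagents that add atoms: triphenylphosphine, c1ccc(cc1)P(c1ccccc1)c1ccccc1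
Why: SN2 quaternisation of triphenylphosphine by a primary iodide; the salt should crystallise.

Step 3
Reactants: 4 2-bromoprop-2-en-1-ol
Product: 5 1-{[(2-bromoprop-2-en-1-yl)oxy]methyl}-4-methoxybenzene
Conditions: NaH, 4-methoxybenzyl chloride, Bu4NI (cat.), THF/DMF, 0 °C to rt
Reagents that add atoms: 4-methoxybenzyl chloride, COc1ccc(CCl)cc1
Why: Williamson ether synthesis on the allylic alkoxide; the vinyl bromide does not react with alkoxide at this temperature.

Step 4
Reactants: 6 diethyl D-tartrate
Product: 8 diethyl (2S,3S)-2-hydroxy-3-(naphthalen-2-ylmethoxy)butanedioate, via stannylene acetal 7 (not isolated)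
Conditions: Bu2SnO, toluene, reflux (Dean–Stark); then 2-(bromomethyl)naphthalene, CsF, DMF, rt
Reagents that add atoms: 2-(bromomethyl)naphthalene, BrCc1ccc2ccccc2c1
Why: Stannylene-acetal mono-alkylation: fluoride activates one tin-bound oxygen, which is alkylated once; the two hydroxyls of 6 are equivalent, so a single mono-ether forms, and the absence of strong base avoids epimerisation and elimination.

Step 5
Reactants: 8 diethyl (2S,3S)-2-hydroxy-3-(naphthalen-2-ylmethoxy)butanedioate
Product: 9 ethyl (2S,3R)-3,4-dihydroxy-2-(naphthalen-2-ylmethoxy)butanoate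
Conditions: BH3·SMe2 (1.05 equiv), NaBH4 (5 mol %), THF, 0 °C to rt; MeOH
Reagents that add atoms: none
Why: Hydroxyl-directed borane reduction: the free C8 hydroxyl forms an alkoxyborane that delivers hydride only to the adjacent ester, so the ester next to the naphthylmethyl ether (C10) is kept and the two termini are told apart; 9 is silylated at once to forestall lactonisation.

Step 6
Reactants: 9 ethyl (2S,3R)-3,4-dihydroxy-2-(naphthalen-2-ylmethoxy)butanoate
Product: 11 ethyl (2S,3R)-3-[(tert-butyldimethylsilyl)oxy]-2-(naphthalen-2-ylmethoxy)-4-[(triethylsilyl)oxy]butanoate, via primary triethylsilyl ether 10 (not isolated)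
Conditions: Et3SiCl (1.05 equiv), imidazole, CH2Cl2, −20 °C; then t-BuMe2SiOTf, 2,6-lutidine, −20 to 0 °C
Reagents that add atoms: chlorotriethylsilane, CC[Si](Cl)(CC)CC; tert-butyldimethylsilyl trifluoromethanesulfonate, CC(C)(C)[Si](C)(C)OS(=O)(=O)C(F)(F)F
Why: Sequential silylation by reactivity: the primary hydroxyl takes the silyl chloride at low temperature and the hindered secondary hydroxyl then needs the silyl triflate; the primary triethylsilyl ether can later be oxidised directly, and the bulky silyl ether on O8 is the non-chelating group needed in step 12.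

Step 7
Reactants: 11 ethyl (2S,3R)-3-[(tert-butyldimethylsilyl)oxy]-2-(naphthalen-2-ylmethoxy)-4-[(triethylsilyl)oxy]butanoate
Product: 13 (3S,4R)-4-[(tert-butyldimethylsilyl)oxy]-3-(naphthalen-2-ylmethoxy)-5-[(triethylsilyl)oxy]pentan-2-one, via Weinreb amide 12 (not isolated)
Conditions: MeNH(OMe)·HCl, i-PrMgCl, THF, −20 °C; then MeMgBr, 0 °C; aq. NH4Cl
Reagents that add atoms: methylmagnesium bromide, C[Mg]Br
Why: Weinreb ketone synthesis in one flask: the magnesium amide converts the ester to the N-methoxy-N-methylamide, whose chelated tetrahedral adduct with MeMgBr stops at the ketone; the cold, weakly basic medium should leave C9 untouched.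

Step 8
Reactants: 13 (3S,4R)-4-[(tert-butyldimethylsilyl)oxy]-3-(naphthalen-2-ylmethoxy)-5-[(triethylsilyl)oxy]pentan-2-one; 3 triphenyl[5-(trimethylsilyl)pent-4-yn-1-yl]phosphonium iodide
Product: 15 Z-enyne, tert-butyldimethyl{[(2R,3R,4Z)-4-methyl-3-(naphthalen-2-ylmethoxy)-1-[(triethylsilyl)oxy]-9-(trimethylsilyl)non-4-en-8-yn-2-yl]oxy}silane, via phosphorus ylide 14 (not isolated)
Conditions: 3, KN(SiMe3)2, THF, −78 to 0 °C; then 13, −78 °C to rt
Reagents that add atoms: none
Why: Wittig olefination with a non-stabilised, salt-free ylide: with α-alkoxy methyl ketones the ylide substituent ends cis to the oxygenated carbon, which here is the Z alkene C1=C10; the C-silyl group keeps the alkyne from being deprotonated here and in the later organometallic steps.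

Step 9
Reactants: 15 Z-enyne (primary triethylsilyl ether)
Product: 16 (2S,3R,4Z)-2-[(tert-butyldimethylsilyl)oxy]-4-methyl-3-(naphthalen-2-ylmethoxy)-9-(trimethylsilyl)non-4-en-8-ynal
Conditions: (COCl)2, DMSO, CH2Cl2, −78 to −40 °C; Et3N, −78 °C to rt
Reagents that add atoms: none
Why: Swern oxidation applied directly to a primary triethylsilyl ether: the chlorosulfonium salt exchanges at the unhindered O–Si bond and the alkoxysulfonium ylide collapses to the aldehyde, while the secondary tert-butyldimethylsilyl ether stays; the aldehyde is used at once.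

Step 10
Reactants: 16 C7 aldehyde; 5 1-{[(2-bromoprop-2-en-1-yl)oxy]methyl}-4-methoxybenzene
Product: 18 (4R,5R,6Z)-4-[(tert-butyldimethylsilyl)oxy]-2-{[(4-methoxyphenyl)methoxy]methyl}-6-methyl-5-(naphthalen-2-ylmethoxy)-11-(trimethylsilyl)undeca-1,6-dien-10-yn-3-ol (both C3 epimers), via alkenyllithium 17 (not isolated)
Conditions: 5, t-BuLi (2 equiv per 5), Et2O, −78 °C; then 16, −78 °C; aq. NH4Cl
Reagents that add atoms: none
Why: Bromine–lithium exchange gives the 2-lithioallyl ether, which is stable at −78 °C and adds 1,2 to the aldehyde; the new carbinol (target C7) is oxidised in the next step, so its configuration does not matter.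

Step 11
Reactants: 18 allylic alcohol (epimers at C3)
Product: 19 (4S,5R,6Z)-4-[(tert-butyldimethylsilyl)oxy]-2-{[(4-methoxyphenyl)methoxy]methyl}-6-methyl-5-(naphthalen-2-ylmethoxy)-11-(trimethylsilyl)undeca-1,6-dien-10-yn-3-one
Conditions: Dess–Martin periodinane, NaHCO3, CH2Cl2, 0 °C to rt
Reagents that add atoms: none
Why: Dess–Martin oxidation of a secondary allylic alcohol under buffered, non-basic conditions; both epimers converge on one enone and C8 is not enolised.

Step 12
Reactants: 19 enone
Product: 21 (2R,3S,4R,5Z)-3-[(tert-butyldimethylsilyl)oxy]-2-{3-[(4-methoxyphenyl)methoxy]prop-1-en-2-yl}-5-methyl-4-(naphthalen-2-ylmethoxy)dec-5-en-9-yne-1,2-diol, via β-hydroxysilane 20 (not isolated)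
Conditions: (i-PrO)Me2SiCH2MgCl (from the chloromethylsilane and Mg), CeCl3, THF, −78 °C; then 30% H2O2, KF, KHCO3, MeOH/THF, rt
Reagents that add atoms: [(isopropoxy)dimethylsilyl]methylmagnesium chloride, CC(C)O[Si](C)(C)C[Mg]Cl; hydrogen peroxide, OO
Why: Nucleophilic hydroxymethylation: the silylmethyl reagent, made non-basic and 1,2-selective by CeCl3, should attack the C7 carbonyl anti to the C8 silyloxy group (Felkin–Anh; the silyl ether is the poorest donor, so any chelate forms through the C9 and C12 benzylic ether oxygens and leaves the same face open), which gives the C7 configuration drawn. Tamao oxidation then turns C–Si into C–OH, and fluoride in methanol is expected to cleave the alkynyl C–Si bond in the same operation.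

Step 13
Reactants: 21 diol with terminal alkyne
Product: 22 tert-butyl{[(2R,3S,4R,5Z)-2-{3-[(4-methoxyphenyl)methoxy]prop-1-en-2-yl}-5-methyl-4-(naphthalen-2-ylmethoxy)-1,2-bis[(triethylsilyl)oxy]dec-5-en-9-yn-3-yl]oxy}dimethylsilane
Conditions: Et3SiOTf (3 equiv), 2,6-lutidine, CH2Cl2, −78 to 0 °C
Reagents that add atoms: triethylsilyl trifluoromethanesulfonate, CC[Si](CC)(CC)OS(=O)(=O)C(F)(F)F
Why: Silyl triflate with a hindered pyridine base silylates both the primary and the tertiary hydroxyl; capping C7 before oxidation avoids a free tertiary α-hydroxy aldehyde.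

Step 14
Reactants: 22 bis(triethylsilyl) ether
Product: 23 (2S,3S,4R,5Z)-3-[(tert-butyldimethylsilyl)oxy]-2-{3-[(4-methoxyphenyl)methoxy]prop-1-en-2-yl}-5-methyl-4-(naphthalen-2-ylmethoxy)-2-[(triethylsilyl)oxy]dec-5-en-9-ynal
Conditions: (COCl)2, DMSO, CH2Cl2, −78 to −30 °C; Et3N, −78 °C to rt
Reagents that add atoms: none
Why: Swern oxidation of the primary triethylsilyl ether as in step 9; the tertiary and secondary silyl ethers cannot be oxidised and remain, and the aldehyde has no α-hydrogen and cannot epimerise.

Step 15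
Reactants: 23 alkynal
Product: 24 (1S,2R,3S,4R,5Z,9E)-3-[(tert-butyldimethylsilyl)oxy]-2-{3-[(4-methoxyphenyl)methoxy]prop-1-en-2-yl}-5,9-dimethyl-4-(naphthalen-2-ylmethoxy)-2-[(triethylsilyl)oxy]cyclodeca-5,9-dien-1-ol
Conditions: Ni(cod)2 (25 mol %), 1,3-dimesitylimidazol-2-ylidene (IMes, 25 mol %), ZnMe2 (3 equiv), toluene, 45 °C, 23 added over 12 h to 2 mM; aq. NH4Cl
Reagents that add atoms: dimethylzinc, C[Zn]C
Why: Proposed new method: zerovalent nickel carrying one 1,3-dimesitylimidazol-2-ylidene ligand should bind the aldehyde and the terminal alkyne of 23 and couple them oxidatively to an oxanickelacyclopentene of divalent nickel in which C5–C6 is formed and the metal sits on C4; ZnMe2 then passes a methyl group to nickel (zinc taking the alkoxide) and reductive elimination forms C4–CH3 and returns zerovalent nickel. The closest known reaction types are the nickel-catalysed reductive macrocyclisation of ynals with silanes, which closes large rings in the endocyclic sense when the alkyne is terminal and the carbene ligand is small, and the nickel-catalysed alkylative cyclisation of ynals with organozincs, which closes small rings in the exocyclic sense; methyl transfer combined with an endocyclic ten-membered closure has not been shown. The ring closes in the endocyclic mode (both alkyne carbons inside the ten-membered ring): the unsubstituted terminus C5 bonds to the carbonyl carbon, so the tether on C4 lies next to nickel and away from the mesityl groups. Because C6 and nickel are held cis in the five-membered metallacycle and reductive elimination keeps that geometry, the methyl group ends cis to C6, which is the E alkene, with no alkenyl halide to prepare. The new stereocentre C6 is set under the influence of the adjacent fully substituted C7: with the C7–OSiEt3 bond anti to the forming C5–C6 bond and the ring-bearing C8 branch turned away from the ligated nickel–oxygen end, the 6S carbinol drawn should result, but this facial preference is not secured. The step needs ring closure to outrun oligomerisation and direct methyl addition to the aldehyde, which high dilution with slow addition and the low reactivity of ZnMe2 towards a hindered aldehyde should provide; the two existing alkenes, the benzylic ethers and the silyl ethers are not substrates for the catalyst, and no enoate is present yet.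

Step 16
Reactants: 24 cyclodecadienol
Product: 25 (1S,2R,3S,4R,5Z,9E)-3-[(tert-butyldimethylsilyl)oxy]-2-(3-hydroxyprop-1-en-2-yl)-5,9-dimethyl-4-(naphthalen-2-ylmethoxy)-2-[(triethylsilyl)oxy]cyclodeca-5,9-dien-1-ol
Conditions: DDQ (1.2 equiv), CH2Cl2/pH 7 buffer, 0 °C
Reagents that add atoms: none
Why: Oxidative cleavage of the 4-methoxybenzyl ether by hydride abstraction and hydrolysis; the more electron-rich 4-methoxybenzyl group reacts well before the 2-naphthylmethyl ether, and buffered water intercepts the oxocarbenium ion before the C6 hydroxyl can.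

Step 17
Reactants: 25 2-methylene-1,4-diol
Product: 27 (3aR,4S,5R,6Z,10E,11aS)-4-[(tert-butyldimethylsilyl)oxy]-6,10-dimethyl-3-methylidene-5-(naphthalen-2-ylmethoxy)-3a-[(triethylsilyl)oxy]-3a,4,5,8,9,11a-hexahydrocyclodeca[b]furan-2(3H)-one, via lactol 26 (not isolated)
Conditions: TEMPO (2,2,6,6-tetramethylpiperidin-1-oxyl, 30 mol %), PhI(OAc)2 (3 equiv), CH2Cl2, rt
Reagents that add atoms: none
Why: Oxidative lactonisation: the oxoammonium species oxidises the primary allylic alcohol far faster than the hindered secondary one, the enal is trapped by the C6 hydroxyl as a five-membered lactol and this is oxidised to the lactone; the C6–O bond is never broken, so C6 keeps its configuration and the fusion is cis.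

Step 18
Reactants: 27 lactone
Product: 28 (3aR,4S,5R,6Z,10E,11aS)-4-[(tert-butyldimethylsilyl)oxy]-5-hydroxy-6,10-dimethyl-3-methylidene-3a-[(triethylsilyl)oxy]-3a,4,5,8,9,11a-hexahydrocyclodeca[b]furan-2(3H)-one
Conditions: DDQ (3 equiv), CH2Cl2/H2O, rt
Reagents that add atoms: none
Why: With the 4-methoxybenzyl group gone, excess DDQ cleaves the 2-naphthylmethyl ether by the same oxidative mechanism; the silyl ethers and the electron-poor methylene lactone are not affected.

Step 19
Reactants: 28 C9 alcohol; 29 angelic acid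
Product: 31 (3aR,4S,5R,6Z,10E,11aS)-4-[(tert-butyldimethylsilyl)oxy]-6,10-dimethyl-3-methylidene-2-oxo-3a-[(triethylsilyl)oxy]-2,3,3a,4,5,8,9,11a-octahydrocyclodeca[b]furan-5-yl (2Z)-2-methylbut-2-enoate, via mixed anhydride 30 (not isolated)
Conditions: 29, 2,4,6-trichlorobenzoyl chloride, Et3N, toluene, rt; then 28, toluene, 75 °C
Reagents that add atoms: none
Why: Yamaguchi esterification run without a nucleophilic pyridine catalyst: the alcohol attacks the less hindered angeloyl carbonyl of the mixed anhydride, and the absence of a conjugate-adding catalyst keeps the Z geometry; C9–OH is the only free hydroxyl.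

Step 20
Reactants: 31 bis-silyl ether of the target
Product: 32 CNP0303917.1, (3aS,4S,5R,6Z,10E,11aS)-3a,4-dihydroxy-6,10-dimethyl-3-methylidene-2-oxo-2,3,3a,4,5,8,9,11a-octahydrocyclodeca[b]furan-5-yl (2Z)-2-methylbut-2-enoate
Conditions: HF·pyridine, pyridine, THF, 0 °C to rt
Reagents that add atoms: none
Why: Fluoride-mediated cleavage of both silyl ethers in a slightly acidic, non-nucleophilic medium, which should avoid acyl migration from O9 to O8, conjugate addition to the methylene lactone and acid-induced transannular reactions.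

## Compound list

1 | 5-(trimethylsilyl)pent-4-yn-1-ol | OCCCC#C[Si](C)(C)C | starting material
2 | (5-iodopent-1-yn-1-yl)trimethylsilane | ICCCC#C[Si](C)(C)C | intermediate
3 | triphenyl[5-(trimethylsilyl)pent-4-yn-1-yl]phosphonium iodide | C[Si](C)(C)C#CCCC[P+](c1ccccc1)(c1ccccc1)c1ccccc1.[I-] | intermediate
4 | 2-bromoprop-2-en-1-ol | OCC(Br)=C | starting material
5 | 1-{[(2-bromoprop-2-en-1-yl)oxy]methyl}-4-methoxybenzene | C=C(Br)COCc1ccc(OC)cc1 | intermediate
6 | diethyl D-tartrate, diethyl (2S,3S)-2,3-dihydroxybutanedioate | CCOC(=O)[C@@H](O)[C@H](O)C(=O)OCC | starting material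
7 | stannylene acetal, diethyl (4S,5S)-2,2-dibutyl-1,3,2-dioxastannolane-4,5-dicarboxylate (not isolated) | CCOC(=O)[C@H]1O[Sn](CCCC)(CCCC)O[C@@H]1C(=O)OCC | intermediate
8 | diethyl (2S,3S)-2-hydroxy-3-(naphthalen-2-ylmethoxy)butanedioate | CCOC(=O)[C@@H](O)[C@H](OCc1ccc2ccccc2c1)C(=O)OCC | intermediate
9 | ethyl (2S,3R)-3,4-dihydroxy-2-(naphthalen-2-ylmethoxy)butanoate | OC[C@@H](O)[C@H](OCc1ccc2ccccc2c1)C(=O)OCC | intermediate
10 | ethyl (2S,3R)-3-hydroxy-2-(naphthalen-2-ylmethoxy)-4-[(triethylsilyl)oxy]butanoate (not isolated) | CC[Si](CC)(CC)OC[C@@H](O)[C@H](OCc1ccc2ccccc2c1)C(=O)OCC | intermediate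
11 | ethyl (2S,3R)-3-[(tert-butyldimethylsilyl)oxy]-2-(naphthalen-2-ylmethoxy)-4-[(triethylsilyl)oxy]butanoate | CC[Si](CC)(CC)OC[C@@H](O[Si](C)(C)C(C)(C)C)[C@H](OCc1ccc2ccccc2c1)C(=O)OCC | intermediate
12 | (2S,3R)-3-[(tert-butyldimethylsilyl)oxy]-N-methoxy-N-methyl-2-(naphthalen-2-ylmethoxy)-4-[(triethylsilyl)oxy]butanamide (not isolated) | CC[Si](CC)(CC)OC[C@@H](O[Si](C)(C)C(C)(C)C)[C@H](OCc1ccc2ccccc2c1)C(=O)N(C)OC | intermediate
13 | (3S,4R)-4-[(tert-butyldimethylsilyl)oxy]-3-(naphthalen-2-ylmethoxy)-5-[(triethylsilyl)oxy]pentan-2-one | CC[Si](CC)(CC)OC[C@@H](O[Si](C)(C)C(C)(C)C)[C@H](OCc1ccc2ccccc2c1)C(C)=O | intermediate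
14 | triphenyl[5-(trimethylsilyl)pent-4-yn-1-ylidene]phosphorane (not isolated) | C[Si](C)(C)C#CCCC=P(c1ccccc1)(c1ccccc1)c1ccccc1 | intermediate
15 | tert-butyldimethyl{[(2R,3R,4Z)-4-methyl-3-(naphthalen-2-ylmethoxy)-1-[(triethylsilyl)oxy]-9-(trimethylsilyl)non-4-en-8-yn-2-yl]oxy}silane | CC[Si](CC)(CC)OC[C@@H](O[Si](C)(C)C(C)(C)C)[C@H](OCc1ccc2ccccc2c1)/C(C)=C\CCC#C[Si](C)(C)C | intermediate
16 | (2S,3R,4Z)-2-[(tert-butyldimethylsilyl)oxy]-4-methyl-3-(naphthalen-2-ylmethoxy)-9-(trimethylsilyl)non-4-en-8-ynal | O=C[C@@H](O[Si](C)(C)C(C)(C)C)[C@H](OCc1ccc2ccccc2c1)/C(C)=C\CCC#C[Si](C)(C)C | intermediate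
17 | {3-[(4-methoxyphenyl)methoxy]prop-1-en-2-yl}lithium (not isolated) | [Li]C(=C)COCc1ccc(OC)cc1 | intermediate
18 | (4R,5R,6Z)-4-[(tert-butyldimethylsilyl)oxy]-2-{[(4-methoxyphenyl)methoxy]methyl}-6-methyl-5-(naphthalen-2-ylmethoxy)-11-(trimethylsilyl)undeca-1,6-dien-10-yn-3-ol, both C3 epimers | C=C(COCc1ccc(OC)cc1)C(O)[C@@H](O[Si](C)(C)C(C)(C)C)[C@H](OCc2ccc3ccccc3c2)/C(C)=C\CCC#C[Si](C)(C)C | intermediate
19 | (4S,5R,6Z)-4-[(tert-butyldimethylsilyl)oxy]-2-{[(4-methoxyphenyl)methoxy]methyl}-6-methyl-5-(naphthalen-2-ylmethoxy)-11-(trimethylsilyl)undeca-1,6-dien-10-yn-3-one | C=C(COCc1ccc(OC)cc1)C(=O)[C@@H](O[Si](C)(C)C(C)(C)C)[C@H](OCc2ccc3ccccc3c2)/C(C)=C\CCC#C[Si](C)(C)C | intermediate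
20 | (3S,4S,5R,6Z)-4-[(tert-butyldimethylsilyl)oxy]-3-{[dimethyl(propan-2-yloxy)silyl]methyl}-2-{[(4-methoxyphenyl)methoxy]methyl}-6-methyl-5-(naphthalen-2-ylmethoxy)-11-(trimethylsilyl)undeca-1,6-dien-10-yn-3-ol (not isolated) | CC(C)O[Si](C)(C)C[C@](O)(C(=C)COCc1ccc(OC)cc1)[C@@H](O[Si](C)(C)C(C)(C)C)[C@H](OCc2ccc3ccccc3c2)/C(C)=C\CCC#C[Si](C)(C)C | intermediate
21 | (2R,3S,4R,5Z)-3-[(tert-butyldimethylsilyl)oxy]-2-{3-[(4-methoxyphenyl)methoxy]prop-1-en-2-yl}-5-methyl-4-(naphthalen-2-ylmethoxy)dec-5-en-9-yne-1,2-diol | OC[C@](O)(C(=C)COCc1ccc(OC)cc1)[C@@H](O[Si](C)(C)C(C)(C)C)[C@H](OCc2ccc3ccccc3c2)/C(C)=C\CCC#C | intermediate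
22 | tert-butyl{[(2R,3S,4R,5Z)-2-{3-[(4-methoxyphenyl)methoxy]prop-1-en-2-yl}-5-methyl-4-(naphthalen-2-ylmethoxy)-1,2-bis[(triethylsilyl)oxy]dec-5-en-9-yn-3-yl]oxy}dimethylsilane | CC[Si](CC)(CC)OC[C@](O[Si](CC)(CC)CC)(C(=C)COCc1ccc(OC)cc1)[C@@H](O[Si](C)(C)C(C)(C)C)[C@H](OCc2ccc3ccccc3c2)/C(C)=C\CCC#C | intermediate
23 | (2S,3S,4R,5Z)-3-[(tert-butyldimethylsilyl)oxy]-2-{3-[(4-methoxyphenyl)methoxy]prop-1-en-2-yl}-5-methyl-4-(naphthalen-2-ylmethoxy)-2-[(triethylsilyl)oxy]dec-5-en-9-ynal | O=C[C@](O[Si](CC)(CC)CC)(C(=C)COCc1ccc(OC)cc1)[C@@H](O[Si](C)(C)C(C)(C)C)[C@H](OCc2ccc3ccccc3c2)/C(C)=C\CCC#C | intermediate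
24 | (1S,2R,3S,4R,5Z,9E)-3-[(tert-butyldimethylsilyl)oxy]-2-{3-[(4-methoxyphenyl)methoxy]prop-1-en-2-yl}-5,9-dimethyl-4-(naphthalen-2-ylmethoxy)-2-[(triethylsilyl)oxy]cyclodeca-5,9-dien-1-ol | O[C@H]1/C=C(\C)CC/C=C(/C)[C@@H](OCc2ccc3ccccc3c2)[C@H](O[Si](C)(C)C(C)(C)C)[C@@]1(O[Si](CC)(CC)CC)C(=C)COCc4ccc(OC)cc4 | intermediate
25 | (1S,2R,3S,4R,5Z,9E)-3-[(tert-butyldimethylsilyl)oxy]-2-(3-hydroxyprop-1-en-2-yl)-5,9-dimethyl-4-(naphthalen-2-ylmethoxy)-2-[(triethylsilyl)oxy]cyclodeca-5,9-dien-1-ol | O[C@H]1/C=C(\C)CC/C=C(/C)[C@@H](OCc2ccc3ccccc3c2)[C@H](O[Si](C)(C)C(C)(C)C)[C@@]1(O[Si](CC)(CC)CC)C(=C)CO | intermediate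
26 | (3aR,4S,5R,6Z,10E,11aS)-4-[(tert-butyldimethylsilyl)oxy]-6,10-dimethyl-3-methylidene-5-(naphthalen-2-ylmethoxy)-3a-[(triethylsilyl)oxy]-2,3,3a,4,5,8,9,11a-octahydrocyclodeca[b]furan-2-ol, either C2 epimer (not isolated) | C=C1C(O)O[C@H]2/C=C(\C)CC/C=C(/C)[C@@H](OCc3ccc4ccccc4c3)[C@H](O[Si](C)(C)C(C)(C)C)[C@@]12O[Si](CC)(CC)CC | intermediate
27 | (3aR,4S,5R,6Z,10E,11aS)-4-[(tert-butyldimethylsilyl)oxy]-6,10-dimethyl-3-methylidene-5-(naphthalen-2-ylmethoxy)-3a-[(triethylsilyl)oxy]-3a,4,5,8,9,11a-hexahydrocyclodeca[b]furan-2(3H)-one | C=C1C(=O)O[C@H]2/C=C(\C)CC/C=C(/C)[C@@H](OCc3ccc4ccccc4c3)[C@H](O[Si](C)(C)C(C)(C)C)[C@@]12O[Si](CC)(CC)CC | intermediate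
28 | (3aR,4S,5R,6Z,10E,11aS)-4-[(tert-butyldimethylsilyl)oxy]-5-hydroxy-6,10-dimethyl-3-methylidene-3a-[(triethylsilyl)oxy]-3a,4,5,8,9,11a-hexahydrocyclodeca[b]furan-2(3H)-one | C=C1C(=O)O[C@H]2/C=C(\C)CC/C=C(/C)[C@@H](O)[C@H](O[Si](C)(C)C(C)(C)C)[C@@]12O[Si](CC)(CC)CC | intermediate
29 | angelic acid, (2Z)-2-methylbut-2-enoic acid | C/C=C(/C)C(O)=O | starting material
30 | (2Z)-2-methylbut-2-enoic 2,4,6-trichlorobenzoic anhydride (not isolated) | C/C=C(/C)C(=O)OC(=O)c1c(Cl)cc(Cl)cc1Cl | intermediate
31 | (3aR,4S,5R,6Z,10E,11aS)-4-[(tert-butyldimethylsilyl)oxy]-6,10-dimethyl-3-methylidene-2-oxo-3a-[(triethylsilyl)oxy]-2,3,3a,4,5,8,9,11a-octahydrocyclodeca[b]furan-5-yl (2Z)-2-methylbut-2-enoate | C=C1C(=O)O[C@H]2/C=C(\C)CC/C=C(/C)[C@@H](OC(=O)/C(C)=C\C)[C@H](O[Si](C)(C)C(C)(C)C)[C@@]12O[Si](CC)(CC)CC | intermediate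
32 | CNP0303917.1, (3aS,4S,5R,6Z,10E,11aS)-3a,4-dihydroxy-6,10-dimethyl-3-methylidene-2-oxo-2,3,3a,4,5,8,9,11a-octahydrocyclodeca[b]furan-5-yl (2Z)-2-methylbut-2-enoate | C=C1C(=O)O[C@H]2/C=C(\C)CC/C=C(/C)[C@@H](OC(=O)/C(C)=C\C)[C@H](O)[C@@]12O | target

## Step count and least certain steps

Total step count: 20. Longest linear sequence: 17 steps (steps 4 to 20, from 6 to 32); steps 1–2 and step 3 are side branches.

**Step 15 (key step).** The closure may take the exocyclic course (C4–C6 bond, nine-membered ring), the terminal alkyne may oligomerise, methyl may add directly to the aldehyde, and the facial selectivity at C6 may be poor, because a ten-membered transition state containing the future E alkene is strained and the C7 centre is the only control element. The fallback uses known chemistry and sets out from 22. Zirconium-catalysed carboalumination of the terminal alkyne (AlMe3, Cp2ZrCl2, then I2) gives the (E)-alkenyl iodide F1, in which the methyl is already on C4 and cis to iodine. Swern oxidation of its primary triethylsilyl ether gives the iodo aldehyde F2. Nozaki–Hiyama–Kishi cyclisation (CrCl2, catalytic NiCl2, DMSO/THF, high dilution) closes C5–C6 and returns to 24. If this or the nickel closure delivers mainly the C6-epimeric alcohol F3, oxidation with Dess–Martin periodinane gives the ring enone F4, and Luche reduction (NaBH4, CeCl3) from the more open face is used to return to 24.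

**Step 12.** The hydroxymethyl reagent may add with poor facial selectivity, through competing chelation of the metal by the C8 silyl ether, or may add in the conjugate sense to the unhindered methylene of the enone. The fallback replaces the magnesium/cerium reagent and the C–Si oxidation by a non-chelating lithium carbanion and an acetal cleavage. From 19, [(1-ethoxyethoxy)methyl]lithium (from the tributylstannane and n-BuLi, THF, −78 °C) gives the tertiary alcohol with an acetal-protected hydroxymethyl group F5. Pyridinium p-toluenesulfonate in methanol frees the silylated-alkyne diol F6, and K2CO3 in methanol removes the alkynyl silyl group to return to 21.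

**Step 8.** The Z selectivity may erode, or the basic ylide may enolise ketone 13 with β-elimination of the C8 silyloxy group. The fallback builds the alkene from an enol triflate and sets out from 12, isolated for this purpose.
- Claisen-type acylation of the lithium enolate of ethyl acetate gives the β-keto ester F7.
- E-selective triflation (Tf2O, aqueous Me4NOH, two-phase) gives the (E)-enol triflate F8.
- Me2CuLi replaces the triflate with retention and gives the (Z)-3-methyl enoate F9.
- i-Bu2AlH reduces it to the allylic alcohol F10, and CBr4/PPh3 gives the allylic bromide F11.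
- Alkylation with lithiated 1-(trimethylsilyl)propyne returns to 15.

**Step 14.** The direct oxidation may stall because the primary silyl ether is neopentyl-like, and forcing it may lead to loss of the tertiary silyl ether. The fallback separates the two events. From 22, pyridinium p-toluenesulfonate in MeOH/CH2Cl2 at 0 °C removes only the primary triethylsilyl group and gives the primary alcohol F12, and Dess–Martin oxidation returns to 23.

**Step 19.** Acylation of the hindered C9 hydroxyl may be slow, and prolonged heating may isomerise the angelate to the tiglate. The fallback builds the Z alkene on the ester instead of transferring it. From 28, esterification with 2-[bis(2,2,2-trifluoroethoxy)phosphoryl]propanoic acid (N,N'-dicyclohexylcarbodiimide, 4-(dimethylamino)pyridine) gives the phosphonate ester F13. Still–Gennari olefination with acetaldehyde (KN(SiMe3)2, 18-crown-6, THF, −78 °C) is Z-selective and returns to 31.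

## Further compounds

F1 | step 15 | tert-butyl{[(2R,3S,4R,5Z,9E)-10-iodo-2-{3-[(4-methoxyphenyl)methoxy]prop-1-en-2-yl}-5,9-dimethyl-4-(naphthalen-2-ylmethoxy)-1,2-bis[(triethylsilyl)oxy]deca-5,9-dien-3-yl]oxy}dimethylsilane | CC[Si](CC)(CC)OC[C@](O[Si](CC)(CC)CC)(C(=C)COCc1ccc(OC)cc1)[C@@H](O[Si](C)(C)C(C)(C)C)[C@H](OCc2ccc3ccccc3c2)/C(C)=C\CC/C(C)=C/I
F2 | step 15 | (2S,3S,4R,5Z,9E)-3-[(tert-butyldimethylsilyl)oxy]-10-iodo-2-{3-[(4-methoxyphenyl)methoxy]prop-1-en-2-yl}-5,9-dimethyl-4-(naphthalen-2-ylmethoxy)-2-[(triethylsilyl)oxy]deca-5,9-dienal | O=C[C@](O[Si](CC)(CC)CC)(C(=C)COCc1ccc(OC)cc1)[C@@H](O[Si](C)(C)C(C)(C)C)[C@H](OCc2ccc3ccccc3c2)/C(C)=C\CC/C(C)=C/I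
F3 | step 15 | (1R,2R,3S,4R,5Z,9E)-3-[(tert-butyldimethylsilyl)oxy]-2-{3-[(4-methoxyphenyl)methoxy]prop-1-en-2-yl}-5,9-dimethyl-4-(naphthalen-2-ylmethoxy)-2-[(triethylsilyl)oxy]cyclodeca-5,9-dien-1-ol (C6 epimer of 24) | O[C@@H]1/C=C(\C)CC/C=C(/C)[C@@H](OCc2ccc3ccccc3c2)[C@H](O[Si](C)(C)C(C)(C)C)[C@@]1(O[Si](CC)(CC)CC)C(=C)COCc4ccc(OC)cc4
F4 | step 15 | (2S,3S,4R,5Z,9E)-3-[(tert-butyldimethylsilyl)oxy]-2-{3-[(4-methoxyphenyl)methoxy]prop-1-en-2-yl}-5,9-dimethyl-4-(naphthalen-2-ylmethoxy)-2-[(triethylsilyl)oxy]cyclodeca-5,9-dien-1-one | O=C1/C=C(\C)CC/C=C(/C)[C@@H](OCc2ccc3ccccc3c2)[C@H](O[Si](C)(C)C(C)(C)C)[C@@]1(O[Si](CC)(CC)CC)C(=C)COCc4ccc(OC)cc4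
F5 | step 12 | (3R,4S,5R,6Z)-4-[(tert-butyldimethylsilyl)oxy]-3-[(1-ethoxyethoxy)methyl]-2-{[(4-methoxyphenyl)methoxy]methyl}-6-methyl-5-(naphthalen-2-ylmethoxy)-11-(trimethylsilyl)undeca-1,6-dien-10-yn-3-ol, both acetal epimers | CCOC(C)OC[C@](O)(C(=C)COCc1ccc(OC)cc1)[C@@H](O[Si](C)(C)C(C)(C)C)[C@H](OCc2ccc3ccccc3c2)/C(C)=C\CCC#C[Si](C)(C)C
F6 | step 12 | (2R,3S,4R,5Z)-3-[(tert-butyldimethylsilyl)oxy]-2-{3-[(4-methoxyphenyl)methoxy]prop-1-en-2-yl}-5-methyl-4-(naphthalen-2-ylmethoxy)-10-(trimethylsilyl)dec-5-en-9-yne-1,2-diol | OC[C@](O)(C(=C)COCc1ccc(OC)cc1)[C@@H](O[Si](C)(C)C(C)(C)C)[C@H](OCc2ccc3ccccc3c2)/C(C)=C\CCC#C[Si](C)(C)C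
F7 | step 8 | ethyl (4S,5R)-5-[(tert-butyldimethylsilyl)oxy]-4-(naphthalen-2-ylmethoxy)-3-oxo-6-[(triethylsilyl)oxy]hexanoate | CC[Si](CC)(CC)OC[C@@H](O[Si](C)(C)C(C)(C)C)[C@H](OCc1ccc2ccccc2c1)C(=O)CC(=O)OCC
F8 | step 8 | ethyl (2E,4S,5R)-5-[(tert-butyldimethylsilyl)oxy]-4-(naphthalen-2-ylmethoxy)-6-[(triethylsilyl)oxy]-3-{[(trifluoromethyl)sulfonyl]oxy}hex-2-enoate | CC[Si](CC)(CC)OC[C@@H](O[Si](C)(C)C(C)(C)C)[C@H](OCc1ccc2ccccc2c1)/C(OS(=O)(=O)C(F)(F)F)=C\C(=O)OCC
F9 | step 8 | ethyl (2Z,4R,5R)-5-[(tert-butyldimethylsilyl)oxy]-3-methyl-4-(naphthalen-2-ylmethoxy)-6-[(triethylsilyl)oxy]hex-2-enoate | CC[Si](CC)(CC)OC[C@@H](O[Si](C)(C)C(C)(C)C)[C@H](OCc1ccc2ccccc2c1)/C(C)=C\C(=O)OCC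
F10 | step 8 | (2Z,4R,5R)-5-[(tert-butyldimethylsilyl)oxy]-3-methyl-4-(naphthalen-2-ylmethoxy)-6-[(triethylsilyl)oxy]hex-2-en-1-ol | CC[Si](CC)(CC)OC[C@@H](O[Si](C)(C)C(C)(C)C)[C@H](OCc1ccc2ccccc2c1)/C(C)=C\CO
F11 | step 8 | {[(2R,3R,4Z)-6-bromo-4-methyl-3-(naphthalen-2-ylmethoxy)-1-[(triethylsilyl)oxy]hex-4-en-2-yl]oxy}(tert-butyl)dimethylsilane | CC[Si](CC)(CC)OC[C@@H](O[Si](C)(C)C(C)(C)C)[C@H](OCc1ccc2ccccc2c1)/C(C)=C\CBr
F12 | step 14 | (2R,3S,4R,5Z)-3-[(tert-butyldimethylsilyl)oxy]-2-{3-[(4-methoxyphenyl)methoxy]prop-1-en-2-yl}-5-methyl-4-(naphthalen-2-ylmethoxy)-2-[(triethylsilyl)oxy]dec-5-en-9-yn-1-ol | OC[C@](O[Si](CC)(CC)CC)(C(=C)COCc1ccc(OC)cc1)[C@@H](O[Si](C)(C)C(C)(C)C)[C@H](OCc2ccc3ccccc3c2)/C(C)=C\CCC#C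
F13 | step 19 | (3aR,4S,5R,6Z,10E,11aS)-4-[(tert-butyldimethylsilyl)oxy]-6,10-dimethyl-3-methylidene-2-oxo-3a-[(triethylsilyl)oxy]-2,3,3a,4,5,8,9,11a-octahydrocyclodeca[b]furan-5-yl 2-[bis(2,2,2-trifluoroethoxy)phosphoryl]propanoate, both epimers at the phosphonate carbon | C=C1C(=O)O[C@H]2/C=C(\C)CC/C=C(/C)[C@@H](OC(=O)C(C)P(=O)(OCC(F)(F)F)OCC(F)(F)F)[C@H](O[Si](C)(C)C(C)(C)C)[C@@]12O[Si](CC)(CC)CC
A1 | alternative 1 | methyl 6-O-(tert-butyldimethylsilyl)-2-O-[diazo(diethoxyphosphoryl)acetyl]-3,4-O-isopropylidene-galactopyranoside | CC(C)(C)[Si](C)(C)OC[C@H]1O[C@H](OC)[C@H](OC(=O)C(=[N+]=[N-])P(=O)(OCC)OCC)[C@H]2OC(C)(C)O[C@@H]12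
A2 | alternative 1 | C3-branched galactoside with fused γ-lactone phosphonate (product of the C–H insertion) | CC(C)(C)[Si](C)(C)OC[C@H]1O[C@H](OC)[C@@H]3OC(=O)[C@@H](P(=O)(OCC)OCC)[C@@]34OC(C)(C)O[C@@H]14
A3 | alternative 2 | C9-keto cyclohexenone carrying the C6 4-methoxybenzyl ether, the C7/C8 di-tert-butylsilylene and the C7 N-methoxy-N-methylamide | COc1ccc(CO[C@H]2C=C(C)C(=O)[C@@H]3O[Si](C(C)(C)C)(C(C)(C)C)O[C@]23C(=O)N(C)OC)cc1
A4 | alternative 2 | 1-methylcyclobutene | CC1=CCC1
A5 | alternative 2 | cis,anti,cis photoadduct (cyclohexanone fused to a bicyclo[2.2.0]hexane) | COc1ccc(CO[C@H]2[C@@H]5[C@@]4(C)CC[C@H]4[C@]5(C)C(=O)[C@@H]3O[Si](C(C)(C)C)(C(C)(C)C)O[C@]23C(=O)N(C)OC)cc1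
A6 | alternative 3 | thirteen-membered cyclic ether with the C9 ketone and the C7 silyl enol ether of the prop-2-enyl 2-alkylacrylate (enol ether geometry left open) | COc1ccc(CO[C@@H]2/C=C(\C)CC/C=C(/C)C(=O)COCC(C(=O)OCC=C)=C2O[Si](CC)(CC)CC)cc1
A7 | alternative 3 | ten-membered C8-hydroxy C9-ketone with the prop-2-enyl 2-propenoate on C7 | COc1ccc(CO[C@@H]2/C=C(\C)CC/C=C(/C)C(=O)[C@H](O)[C@@]2(O[Si](CC)(CC)CC)C(=C)C(=O)OCC=C)cc1
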